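The readings were generated by integration on assumed constants; scatter was added.

At 30.0 min, the last reading of each earlier run, the fall of the starting complex had slowed, so I began there.

common to all: starting complex 0.55 M
- theta: incoming ligand 1.3 equiv; scavenger 1.3 equiv; run made earlier
- alpha: incoming ligand 1.3 equiv; scavenger 1.7 equiv; run made earlier
- zeta: incoming ligand 1.3 equiv; scavenger 2 equiv; run made earlier
- east: incoming ligand 1.30 equiv; scavenger 1.50 equiv; time 1.0 h
- north-west: incoming ligand 1.30 equiv; scavenger 2.20 equiv; time 1.0 h

| run | time / min | starting complex / % | complex with three exchanged / % |
|---|---|---|---|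
| theta | 2.50 | 66 | 0 |
| theta | 5.00 | 51 | 6 |
| theta | 8.00 | 39 | 14 |
| theta | 15.0 | 28 | 19 |
| theta | 30.0 | 27 | 22 |
| alpha | 6.00 | 44 | 12 |
| alpha | 12.0 | 33 | 18 |
| alpha | 20.0 | 28 | 19 |
| alpha | 25.0 | 28 | 22 |
| alpha | 30.0 | 24 | 25 |
| zeta | 2.50 | 65 | 2 |
| zeta | 8.00 | 36 | 17 |
| zeta | 15.0 | 31 | 18 |
| zeta | 20.0 | 31 | 20 |
| zeta | 30.0 | 23 | 24 |

(scatter of a reading: 2 percentage points)



1. part of the starting complex that has reacted at the end, east
2. part of the starting complex that has reacted at the end, north-west
3. what raising the equivalents of scavenger from its lowest to its highest value here does to the part of the starting complex that has reacted (changes below 5 percentage points count as none) (it falls / it rises / no change)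

Those last readings averaged 24.7% starting complex and 23.7% complex with three exchanged, so my first estimate for 1.0 h was 75.3% reacted. From theta to zeta the remainder moved by 4 percentage points, and a change counts from 5 points, so I expected no scavenger trend.

But the fall might go on as a slow drift, so I wanted to know how far it could go. Each exchange costs one unit of incoming ligand. The complex with three exchanged takes 3 units, and the unread 51.7% of the complex carries at least one. The charge less these units is 7.33% of the starting complex charged, the spare ligand.

That is a small difference of large numbers, with a scatter of 2.6 points. If every spare unit attacked starting complex, 82.7% would react; if the units sat as second exchanges on the unread complex, the figure would stay at 75.3%. Between their last two readings theta went from 28% to 27%, but alpha from 28% to 24% and zeta from 31% to 23%, so the readings did not exclude a drift. I committed to about 75.3% in both flasks, knowing that my figure might have to rise towards 82.7%.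

The forecast said 78% (73% to 85%) for east and 79% (73% to 86%) for north-west, with no change, on the ground of “leaving little free ligand”. For east it stood above my figure.

The flasks gave 74.9% in east and 74.8% in north-west, a change of −0.1 points, so no change.

    leaving ligand + incoming ligand ⇌ idle adduct, settled at all times (K = 1.00 L mol⁻¹)
    complex with two exchanged + incoming ligand ⇌ leaving ligand + complex with three exchanged (K = 0.750, k = 0.0200 L mol⁻¹ s⁻¹)
    starting complex + incoming ligand → leaving ligand + complex with one exchanged (k = 0.00510 L mol⁻¹ s⁻¹)
    scavenger + leaving ligand → scavenged by-product (k = 0.650 L mol⁻¹ s⁻¹)
    complex with one exchanged + incoming ligand → leaving ligand + complex with two exchanged (k = 0.00350 L mol⁻¹ s⁻¹)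

East ended with 0.018% of its incoming ligand unbound, the limiting reagent. The spare I had read as 7.33% comes, by the same subtraction on east's end state, to 7.95%, and east holds 7.93% complex with two exchanged. The neighbouring flask, charged with 0.780 equiv incoming ligand, ended with 8.50% complex with three exchanged and 46.7% unread complex, which leaves a spare of 5.80%. It holds 5.79% complex with two exchanged, and 55.2% of its starting complex reacted.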